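**Plan**
- Retrosynthesis: the two esters are removed first. The allylic 8-carbinol with its C6=C7 alkene goes back to a 7α,8α-epoxide, and that to a C7=C8 alkene made from an 8-ketone. The 3-carbinol goes back to a C2=C3 isopropyl alkene (hydration), the isopropyl group to a cross-coupling on a 3-ketone, and the 4-carbinol to a 4-ketone.
- The resulting cis-fused hydroazulene-4,8-dione is cut at the ring-fusion bond C3a–C8a and at C6–C7. C7–C8(=O)–C8a(Me) of the seven-membered ring is an oxyallyl cation, C3a=C4(OSi)–C5=C6(Me) is a 2-silyloxydiene, and C1–C3 of the five-membered ring are the three-atom tether, so one intramolecular (4+3) cycloaddition closes both rings.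
- Forward: sulfinate alkylation and Michael addition to acrolein build the cation precursor, a catalytic asymmetric acetate aldol sets one carbinol, and a thioester–boronic acid coupling gives the enone. Double enol silylation and TiCl4 then close both rings, followed by adjustment of C-8, C-4 and C-3 and the two acylations.
- Stereochemistry: the aldol-derived silyloxy centre at C-3 (later sacrificed) directs the cycloaddition, which sets C-3a, C-8a and C-6. C-4 comes from convex-face hydride delivery, C-3 from radical hydration anti to the C-4 substituent, and C-8 from α-face epoxidation followed by anti elimination of the 6α-hydrogen set in the cycloaddition.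

Key step: step 7

Remark: bicyclic compounds are named with azulene locants (C-3 isopropyl carbinol, C-3a ring-fusion CH, C-4 benzoate carbon, C-6 ring methyl carbon, C-8 isovalerate carbon, C-8a angular methyl carbon); α is the face carrying the angular methyl group.
Remark: compounds 3–13 are carried as both epimers at the sulfone-bearing carbon, which becomes the planar cation terminus in step 7.
Remark: (S)-BINOL is expected to give the (R)-carbinol in step 3 with this unbranched aldehyde; the configuration would be confirmed (Mosher ester) before going on, and the other ligand enantiomer used if needed.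

**Route**

Step 1
Reactants: 1 3-chlorobutan-2-one; 2 sodium benzenesulfinate
Product: 3 3-(benzenesulfonyl)butan-2-one (racemic)
Conditions: DMF, rt
Reagents that add atoms: none
Why: SN2 S-alkylation of the sulfinate by the activated α-chloro ketone should give the β-keto sulfone.

Step 2
Reactants: 3 3-(benzenesulfonyl)butan-2-one; 4 prop-2-enal (acrolein)
Product: 5 4-(benzenesulfonyl)-4-methyl-5-oxohexanal (racemic)
Conditions: Et3N (10 mol %), CH2Cl2, 0 °C to rt
Reagents that add atoms: none
Why: Michael addition of the acidic β-keto sulfone to acrolein should create the quaternary carbon that later becomes the cation terminus.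

Step 3
Reactants: 5 4-(benzenesulfonyl)-4-methyl-5-oxohexanal; 6 1-(ethylsulfanyl)-1-(trimethylsilyloxy)ethene
Product: 8 S-ethyl (3R)-6-(benzenesulfonyl)-3-hydroxy-6-methyl-7-oxooctanethioate, via trimethylsilyl aldol ether 7 (not isolated)
Conditions: Ti(OiPr)4 (20 mol %), (S)-BINOL (20 mol %), 4 Å MS, Et2O, −20 °C; then 1 M HCl, THF
Reagents that add atoms: none
Why: Catalytic enantioselective Mukaiyama acetate aldol addition, chemoselective for the aldehyde over the hindered ketone, in which the BINOL–titanium complex selects the aldehyde face and so sets the (R)-carbinol, the only stereocentre brought in from outside.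

Step 4
Reactants: 8 S-ethyl (3R)-6-(benzenesulfonyl)-3-hydroxy-6-methyl-7-oxooctanethioate
Product: 9 S-ethyl (3R)-6-(benzenesulfonyl)-3-[(tert-butyldimethylsilyl)oxy]-6-methyl-7-oxooctanethioate
Conditions: TBSCl, imidazole, DMF, rt
Reagents that add atoms: tert-butyl(chloro)dimethylsilane CC(C)(C)[Si](C)(C)Cl
Why: Standard silylation of the secondary alcohol gives the bulky ether that will later direct the cycloaddition.

Step 5
Reactants: 9 silyl ether thioester; 10 (E)-prop-1-en-1-ylboronic acid
Product: 11 (2E,6R)-9-(benzenesulfonyl)-6-[(tert-butyldimethylsilyl)oxy]-9-methylundec-2-ene-4,10-dione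
Conditions: Pd2(dba)3 (2.5 mol %), tri(2-furyl)phosphine, copper thiophene-2-carboxylate (CuTC, 1.5 equiv), THF, 50 °C
Reagents that add atoms: none
Why: Liebeskind–Srogl coupling turns the thioester into the (E)-enone under neutral conditions that spare the ketone, the sulfone and the β-silyloxy group.

Step 6
Reactants: 11 enone-diketone
Product: 12 (2E,4Z,6R)-9-(benzenesulfonyl)-4,6,10-tris[(tert-butyldimethylsilyl)oxy]-9-methylundeca-2,4,10-triene
Conditions: TBSOTf (2.5 equiv), Et3N, CH2Cl2, −78 to 0 °C
Reagents that add atoms: tert-butyldimethylsilyl triflate CC(C)(C)[Si](C)(C)OS(=O)(=O)C(F)(F)F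
Why: Soft enolisation should silylate the methyl ketone on its only enolisable side and the enone at the α'-position, giving the cross-conjugated (Z)-2-silyloxydiene and the 2-silyloxyallyl sulfone in one operation.

Step 7
Reactants: 12 bis(silyl enol ether) sulfone
Product: 14 cis-fused (3α,3aα,6β,8aα)-3,4-bis[(tert-butyldimethylsilyl)oxy]-6,8a-dimethyl-2,3,3a,6,7,8a-hexahydroazulen-8(1H)-one, via 2-silyloxyallyl cation 13 (not isolated)
Conditions: TiCl4 (1.1 equiv), 2,6-di-tert-butyl-4-methylpyridine, CH2Cl2, −78 °C, 15 min; Et3N then aq. NaHCO3 at −78 °C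
Reagents that add atoms: none
Why: TiCl4 ionises the tertiary sulfone to the 2-silyloxyallyl cation 13, whose two termini are taken up by the tethered (Z)-2-silyloxydiene in an intramolecular (4+3) cycloaddition (concerted but asynchronous, or alkylation of the enol ether followed by Mukaiyama–Michael closure), after which the silyl oxocarbenium ion at the former central carbon loses its silyl group to chloride and leaves the 8-ketone. The closest known reaction types are the Lewis-acid-promoted intramolecular (4+3) cycloaddition of 2-alkoxyallylic sulfones carrying a diene on a three-atom tether and the (4+3) cycloaddition of 2-silyloxyallyl cations with acyclic dienes. The five-membered ring closes by 5-exo attack of the diene terminus on the methyl-bearing cation terminus (creating the quaternary C-8a and C-3a), and the seven-membered ring by union of the CH2 terminus with the propenyl terminus (7-endo if stepwise). The face of the diene is chosen by the silyloxy stereocentre in the tether: to avoid allylic 1,3-strain with the cis silyloxy group of the (Z)-enol ether its hydrogen eclipses the diene, the OTBS group points away, and the tether can deliver the cation to one face only, which fixes C-3a and C-8a in the absolute sense. The cis ring fusion needs the compact, stacked arrangement, expected to win because the extended one would place the diene over the methyl group that sits in the inner position of the cation, and the 6β-methyl group follows from suprafacial addition to the (E)-propenyl terminus. The step also needs ionisation at the sulfone only and survival of the dienol silyl ether, which the low temperature and the far higher lability of the tertiary, donor-flanked sulfone should secure.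

Step 8
Reactants: 14 cycloadduct ketone
Product: 15 cis-fused (3α,3aα,6β,8aα)-3,4-bis[(tert-butyldimethylsilyl)oxy]-6,8a-dimethyl-1,2,3,3a,6,8a-hexahydroazulen-8-yl trifluoromethanesulfonate
Conditions: KN(SiMe3)2, THF, −78 °C; PhNTf2, −78 to 0 °C
Reagents that add atoms: N-phenylbis(trifluoromethanesulfonimide) O=S(=O)(N(c1ccccc1)S(=O)(=O)C(F)(F)F)C(F)(F)F
Why: The 8-ketone can enolise only towards C-7 because C-8a is quaternary, so kinetic enolate trapping should give a single enol triflate while the 4-ketone stays masked as its silyl enol ether.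

Step 9
Reactants: 15 enol triflate
Product: 16 cis-fused (3α,3aα,6β,8aα)-3,4-bis[(tert-butyldimethylsilyl)oxy]-6,8a-dimethyl-1,2,3,3a,6,8a-hexahydroazulene
Conditions: Pd(PPh3)4 (5 mol %), LiCl, Bu3SnH, THF, 60 °C
Reagents that add atoms: none
Why: Palladium-catalysed hydride reduction of the enol triflate leaves the C7=C8 alkene that later carries oxygen to C-8.

Step 10
Reactants: 16 silyl enol ether
Product: 17 (3α,3aα,6β,8aα)-3-[(tert-butyldimethylsilyl)oxy]-6,8a-dimethyl-2,3,3a,5,6,8a-hexahydroazulen-4(1H)-one
Conditions: Bu4NF (1.1 equiv), AcOH (1.2 equiv), THF, −20 °C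
Reagents that add atoms: none
Why: Buffered fluoride cleaves the enol silyl ether far faster than the alkyl silyl ether and protonates at C-5, so the epimerisable C-3a centre and the β-silyloxy group should be untouched.

Step 11
Reactants: 17 4-ketone
Product: 18 (3α,3aα,4β,6β,8aα)-3-[(tert-butyldimethylsilyl)oxy]-6,8a-dimethyl-1,2,3,3a,4,5,6,8a-octahydroazulen-4-ol
Conditions: LiBH(s-Bu)3, THF, −78 °C; then aq. NH4Cl
Reagents that add atoms: none
Why: The bulky hydride should attack the ketone from the convex α face of the cis-fused bicycle (equatorial-type attack, past the 3a-hydrogen), giving the 4β-alcohol.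

Step 12
Reactants: 18 4β-alcohol; 19 4-[(tert-butyldimethylsilyl)oxy]benzoic acid
Product: 20 (3α,3aα,4β,6β,8aα)-3-[(tert-butyldimethylsilyl)oxy]-6,8a-dimethyl-1,2,3,3a,4,5,6,8a-octahydroazulen-4-yl 4-[(tert-butyldimethylsilyl)oxy]benzoate
Conditions: 19, 2,4,6-trichlorobenzoyl chloride, Et3N, THF, rt; then 18, DMAP, toluene, 40 °C
Reagents that add atoms: none
Why: Yamaguchi esterification through the mixed anhydride acylates the hindered secondary alcohol with retention.

Step 13
Reactants: 20 bis-silyl ester
Product: 21 (3α,3aα,4β,6β,8aα)-3-hydroxy-6,8a-dimethyl-1,2,3,3a,4,5,6,8a-octahydroazulen-4-yl 4-[(tert-butyldimethylsilyl)oxy]benzoate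
Conditions: camphorsulfonic acid (0.2 equiv), MeOH–CH2Cl2 1:1, 0 °C to rt
Reagents that add atoms: none
Why: Acid-catalysed methanolysis removes the alkyl silyl ether selectively, because the electron-poor aryl silyl ether is much less basic and is cleaved far more slowly under acid.

Step 14
Reactants: 21 3α-alcohol
Product: 22 (3aα,4β,6β,8aα)-6,8a-dimethyl-3-oxo-1,2,3,3a,4,5,6,8a-octahydroazulen-4-yl 4-[(tert-butyldimethylsilyl)oxy]benzoate
Conditions: Dess–Martin periodinane, NaHCO3, CH2Cl2, 0 °C to rt
Reagents that add atoms: none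
Why: Neutral, buffered oxidation gives the cyclopentanone without epimerising C-3a or eliminating the β-acyloxy group; the controlling stereocentre has done its work and is given up here.

Step 15
Reactants: 22 3-ketone
Product: 23 (3aα,4β,6β,8aα)-6,8a-dimethyl-3-[(trifluoromethanesulfonyl)oxy]-1,3a,4,5,6,8a-hexahydroazulen-4-yl 4-[(tert-butyldimethylsilyl)oxy]benzoate
Conditions: KN(SiMe3)2, THF, −78 °C; N-(5-chloropyridin-2-yl)triflimide, −78 °C
Reagents that add atoms: N-(5-chloropyridin-2-yl)bis(trifluoromethanesulfonimide) O=S(=O)(N(c1ccc(Cl)cn1)S(=O)(=O)C(F)(F)F)C(F)(F)F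
Why: Kinetic deprotonation should take place at the C-2 methylene and not at the hindered C-3a methine, so the enolate is trapped as the C2=C3 enol triflate without E1cB loss of the benzoate.

Step 16
Reactants: 23 enol triflate; 24 isopropylzinc bromide
Product: 25 (3aα,4β,6β,8aα)-6,8a-dimethyl-3-(propan-2-yl)-1,3a,4,5,6,8a-hexahydroazulen-4-yl 4-[(tert-butyldimethylsilyl)oxy]benzoate
Conditions: Pd(OAc)2 (5 mol %), CPhos (10 mol %), THF–toluene, rt
Reagents that add atoms: none
Why: Negishi coupling of the alkenyl triflate with the secondary alkylzinc reagent, with a ligand chosen to outrun β-hydride isomerisation, installs the isopropyl group; the aryl ester tolerates the organozinc.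

Step 17
Reactants: 25 isopropyl cyclopentene
Product: 27 (3α,3aα,4β,6β,8aα)-3-hydroxy-6,8a-dimethyl-3-(propan-2-yl)-1,2,3,3a,4,5,6,8a-octahydroazulen-4-yl 4-[(tert-butyldimethylsilyl)oxy]benzoate, via tertiary hydroperoxide 26 (not isolated)
Conditions: Mn(dpm)3 (10 mol %, dpm = dipivaloylmethanate), PhSiH3, O2 (1 atm), i-PrOH–CH2Cl2, 0 °C; then P(OEt)3
Reagents that add atoms: dioxygen O=O
Why: Mukaiyama hydration: hydrogen-atom transfer to the trisubstituted alkene gives the tertiary C-3 radical, which O2 should trap on the convex α face anti to the vicinal C-4 substituent (3α-OH, 3β-isopropyl), while the 1,2-disubstituted C7=C8 alkene reacts much more slowly.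

Step 18
Reactants: 27 tertiary alcohol
Product: 28 (3α,3aα,4β,6β,7α,8α,8aα)-7,8-epoxy-3-hydroxy-6,8a-dimethyl-3-(propan-2-yl)decahydroazulen-4-yl 4-[(tert-butyldimethylsilyl)oxy]benzoate
Conditions: mCPBA, NaHCO3, CH2Cl2, 0 °C
Reagents that add atoms: 3-chloroperoxybenzoic acid OOC(=O)c1cccc(Cl)c1
Why: Prilezhaev epoxidation of the only remaining alkene should occur on the α face, because the β face is screened by the pseudo-axial C-1 methylene of the cyclopentane and by the 6β-methyl group; this places the C-8 oxygen α.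

Step 19
Reactants: 28 α-epoxide
Product: 30 (3α,3aα,4β,8α,8aα)-3,8-dihydroxy-6,8a-dimethyl-3-(propan-2-yl)-1,2,3,3a,4,5,8,8a-octahydroazulen-4-yl 4-[(tert-butyldimethylsilyl)oxy]benzoate, via bis(trimethylsilyl) ether 29 (not isolated)
Conditions: TMSOTf (3 equiv), DBU (4 equiv), toluene, 0 °C to rt; then citric acid, MeOH
Reagents that add atoms: trimethylsilyl triflate C[Si](C)(C)OS(=O)(=O)C(F)(F)F (its silyl groups are carried only by 29)
Why: Silyl-triflate/amidine isomerisation of an epoxide to an allyl silyl ether: the epoxide opens at C-7 (the carbon away from the quaternary centre) and DBU removes the anti-periplanar 6α-hydrogen, the only β-hydrogen available, so the alkene forms at C6=C7 and the 8α-oxygen is retained.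

Step 20
Reactants: 30 allylic diol; 31 3-methylbutanoyl chloride
Product: 32 (3α,3aα,4β,8α,8aα)-3-hydroxy-6,8a-dimethyl-8-[(3-methylbutanoyl)oxy]-3-(propan-2-yl)-1,2,3,3a,4,5,8,8a-octahydroazulen-4-yl 4-[(tert-butyldimethylsilyl)oxy]benzoate
Conditions: pyridine, DMAP (cat.), CH2Cl2, 0 °C to rt
Reagents that add atoms: none
Why: Acylation takes the secondary allylic alcohol and leaves the tertiary alcohol, which does not react under these conditions.

Step 21
Reactants: 32 silyl-protected diester
Product: 33 CNP0086724.1, (3S,3aS,4R,8R,8aR)-3-hydroxy-6,8a-dimethyl-8-[(3-methylbutanoyl)oxy]-3-(propan-2-yl)-1,2,3,3a,4,5,8,8a-octahydroazulen-4-yl 4-hydroxybenzoate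
Conditions: Bu4NF, AcOH, THF, 0 °C
Reagents that add atoms: none
Why: Buffered fluoride removes the aryl silyl ether within minutes without touching either ester or the allylic system.

**Compound list**

1 | 3-chlorobutan-2-one (racemic) | CC(=O)C(C)Cl | starting material
2 | sodium benzenesulfinate | [Na+].[O-]S(=O)c1ccccc1 | starting material
3 | 3-(benzenesulfonyl)butan-2-one (racemic) | CC(=O)C(C)S(=O)(=O)c1ccccc1 | intermediate
4 | prop-2-enal (acrolein) | C=CC=O | starting material
5 | 4-(benzenesulfonyl)-4-methyl-5-oxohexanal (racemic) | CC(=O)C(C)(CCC=O)S(=O)(=O)c1ccccc1 | intermediate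
6 | 1-(ethylsulfanyl)-1-(trimethylsilyloxy)ethene | C=C(SCC)O[Si](C)(C)C | starting material
7 | S-ethyl (3R)-6-(benzenesulfonyl)-6-methyl-7-oxo-3-(trimethylsilyloxy)octanethioate (C-6 epimers) | CCSC(=O)C[C@H](O[Si](C)(C)C)CCC(C)(C(C)=O)S(=O)(=O)c1ccccc1 | intermediate (not isolated)
8 | S-ethyl (3R)-6-(benzenesulfonyl)-3-hydroxy-6-methyl-7-oxooctanethioate (C-6 epimers) | CCSC(=O)C[C@H](O)CCC(C)(C(C)=O)S(=O)(=O)c1ccccc1 | intermediate
9 | S-ethyl (3R)-6-(benzenesulfonyl)-3-[(tert-butyldimethylsilyl)oxy]-6-methyl-7-oxooctanethioate | CCSC(=O)C[C@H](O[Si](C)(C)C(C)(C)C)CCC(C)(C(C)=O)S(=O)(=O)c1ccccc1 | intermediate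
10 | (E)-prop-1-en-1-ylboronic acid | C/C=C/B(O)O | starting material
11 | (2E,6R)-9-(benzenesulfonyl)-6-[(tert-butyldimethylsilyl)oxy]-9-methylundec-2-ene-4,10-dione | C/C=C/C(=O)C[C@H](O[Si](C)(C)C(C)(C)C)CCC(C)(C(C)=O)S(=O)(=O)c1ccccc1 | intermediate
12 | (2E,4Z,6R)-9-(benzenesulfonyl)-4,6,10-tris[(tert-butyldimethylsilyl)oxy]-9-methylundeca-2,4,10-triene | C/C=C/C(O[Si](C)(C)C(C)(C)C)=C/[C@H](O[Si](C)(C)C(C)(C)C)CCC(C)(C(=C)O[Si](C)(C)C(C)(C)C)S(=O)(=O)c1ccccc1 | intermediate
13 | 2-silyloxyallyl cation formed from 12 by loss of benzenesulfinate | C/C=C/C(O[Si](C)(C)C(C)(C)C)=C/[C@H](O[Si](C)(C)C(C)(C)C)CC[C+](C)C(=C)O[Si](C)(C)C(C)(C)C | intermediate (not isolated)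
14 | cis-fused (3α,3aα,6β,8aα)-3,4-bis[(tert-butyldimethylsilyl)oxy]-6,8a-dimethyl-2,3,3a,6,7,8a-hexahydroazulen-8(1H)-one | C[C@@H]1CC(=O)[C@]2(C)CC[C@@H](O[Si](C)(C)C(C)(C)C)[C@@H]2C(O[Si](C)(C)C(C)(C)C)=C1 | intermediate
15 | 8-enol triflate of 14 (C7=C8, C4=C5) | C[C@@H]1C=C(OS(=O)(=O)C(F)(F)F)[C@]2(C)CC[C@@H](O[Si](C)(C)C(C)(C)C)[C@@H]2C(O[Si](C)(C)C(C)(C)C)=C1 | intermediate
16 | cis-fused (3α,3aα,6β,8aα)-3,4-bis[(tert-butyldimethylsilyl)oxy]-6,8a-dimethyl-1,2,3,3a,6,8a-hexahydroazulene | C[C@@H]1C=C[C@]2(C)CC[C@@H](O[Si](C)(C)C(C)(C)C)[C@@H]2C(O[Si](C)(C)C(C)(C)C)=C1 | intermediate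
17 | (3α,3aα,6β,8aα)-3-[(tert-butyldimethylsilyl)oxy]-6,8a-dimethyl-2,3,3a,5,6,8a-hexahydroazulen-4(1H)-one | C[C@@H]1C=C[C@]2(C)CC[C@@H](O[Si](C)(C)C(C)(C)C)[C@@H]2C(=O)C1 | intermediate
18 | 4β-alcohol from 17 | C[C@@H]1C=C[C@]2(C)CC[C@@H](O[Si](C)(C)C(C)(C)C)[C@@H]2[C@H](O)C1 | intermediate
19 | 4-[(tert-butyldimethylsilyl)oxy]benzoic acid | OC(=O)c1ccc(O[Si](C)(C)C(C)(C)C)cc1 | starting material
20 | 4β-aryl ester, 3α-silyl ether | C[C@@H]1C=C[C@]2(C)CC[C@@H](O[Si](C)(C)C(C)(C)C)[C@@H]2[C@H](OC(=O)c2ccc(O[Si](C)(C)C(C)(C)C)cc2)C1 | intermediate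
21 | 4β-aryl ester, 3α-alcohol | C[C@@H]1C=C[C@]2(C)CC[C@@H](O)[C@@H]2[C@H](OC(=O)c2ccc(O[Si](C)(C)C(C)(C)C)cc2)C1 | intermediate
22 | 4β-aryl ester, 3-ketone | C[C@@H]1C=C[C@]2(C)CCC(=O)[C@@H]2[C@H](OC(=O)c2ccc(O[Si](C)(C)C(C)(C)C)cc2)C1 | intermediate
23 | 4β-aryl ester, C2=C3 enol triflate | C[C@@H]1C=C[C@]2(C)CC=C(OS(=O)(=O)C(F)(F)F)[C@@H]2[C@H](OC(=O)c2ccc(O[Si](C)(C)C(C)(C)C)cc2)C1 | intermediate
24 | isopropylzinc bromide | CC(C)[Zn]Br | starting material
25 | 4β-aryl ester, 3-isopropyl C2=C3 alkene | C[C@@H]1C=C[C@]2(C)CC=C(C(C)C)[C@@H]2[C@H](OC(=O)c2ccc(O[Si](C)(C)C(C)(C)C)cc2)C1 | intermediate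
26 | 3α-hydroperoxide of 27 | C[C@@H]1C=C[C@]2(C)CC[C@](OO)(C(C)C)[C@@H]2[C@H](OC(=O)c2ccc(O[Si](C)(C)C(C)(C)C)cc2)C1 | intermediate (not isolated)
27 | 4β-aryl ester, 3α-hydroxy-3β-isopropyl, C7=C8 alkene | C[C@@H]1C=C[C@]2(C)CC[C@](O)(C(C)C)[C@@H]2[C@H](OC(=O)c2ccc(O[Si](C)(C)C(C)(C)C)cc2)C1 | intermediate
28 | 7α,8α-epoxide of 27 | C[C@@H]1[C@H]2O[C@H]2[C@]3(C)CC[C@](O)(C(C)C)[C@@H]3[C@H](OC(=O)c3ccc(O[Si](C)(C)C(C)(C)C)cc3)C1 | intermediate
29 | 3α,8α-bis(trimethylsilyl) ether of 30 | CC1=C[C@@H](O[Si](C)(C)C)[C@]2(C)CC[C@](O[Si](C)(C)C)(C(C)C)[C@@H]2[C@H](OC(=O)c2ccc(O[Si](C)(C)C(C)(C)C)cc2)C1 | intermediate (not isolated)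
30 | 3α,8α-diol, C6=C7 alkene, 4β-aryl ester | CC1=C[C@@H](O)[C@]2(C)CC[C@](O)(C(C)C)[C@@H]2[C@H](OC(=O)c2ccc(O[Si](C)(C)C(C)(C)C)cc2)C1 | intermediate
31 | 3-methylbutanoyl chloride | CC(C)CC(Cl)=O | starting material
32 | 8α-isovalerate, 4β-[4-(silyloxy)benzoate] | CC1=C[C@@H](OC(=O)CC(C)C)[C@]2(C)CC[C@](O)(C(C)C)[C@@H]2[C@H](OC(=O)c2ccc(O[Si](C)(C)C(C)(C)C)cc2)C1 | intermediate
33 | CNP0086724.1 | CC1=C[C@@H](OC(=O)CC(C)C)[C@]2(C)CC[C@](O)(C(C)C)[C@@H]2[C@H](OC(=O)c2ccc(O)cc2)C1 | target

**Count and risks**

Total steps: 21. Longest linear sequence: 21 steps (from 1).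

Step 7. The cascade may stop after the first bond (the dienol silyl group is lost to chloride before the seven-membered ring closes), the secondary dienylic silyl ether may ionise instead, or the ring fusion may not be formed cis selectively. The fallback makes the two bonds in separate known operations and sets out from 12. Ionisation with TiCl4 and an aqueous acidic quench at −78 °C would give, after the five-ring closure alone, the monocyclic diketone cis-1-acetyl-2-[(2E)-but-2-enoyl]-3-[(tert-butyldimethylsilyl)oxy]-1-methylcyclopentane F1, whose cis isomer would be separated. TBSOTf and Et3N would then convert the acetyl group into its kinetic silyl enol ether F2, the enone α'-position being a hindered methine. Catalytic TBSOTf in CH2Cl2 at −78 °C would close the seven-membered ring by intramolecular Mukaiyama–Michael addition with silyl transfer to the enone oxygen, which returns to the route at 14.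

Step 19 (with the epoxidation before it). The Lewis-acid-activated epoxide next to the quaternary carbon may rearrange by hydride or alkyl shift, and the facial selectivity of step 18 may be poor. The fallback sets out from 27 and uses a Schenck ene reaction (O2, tetraphenylporphyrin, visible light, CH2Cl2, 0 °C, stopped at partial conversion to limit over-oxidation). The only allylic hydrogen of the C7=C8 alkene is the 6α-hydrogen, so oxygen should be delivered suprafacially to the α face of C-8 while the double bond moves to C6=C7, giving the 8α-hydroperoxide F3. Reduction with PPh3 would give the diol, which returns to the route at 30.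

Step 11. Hydride delivery to the 4-ketone of a flexible seven-membered ring may show poor or reversed facial selectivity. The fallback sets out from 17. If reduction (for example with NaBH4–CeCl3) gives mainly the 4α-alcohol F4, it would be esterified with acid 19 under Mitsunobu conditions (PPh3, diisopropyl azodicarboxylate, toluene), and the inversion at C-4 returns to the route at 20.

**Further compounds**

F1 | step 7 | cis-1-acetyl-2-[(2E)-but-2-enoyl]-3-[(tert-butyldimethylsilyl)oxy]-1-methylcyclopentane (acetyl and butenoyl cis, silyloxy trans to butenoyl) | CC(=O)[C@]1(C)CC[C@@H](O[Si](C)(C)C(C)(C)C)[C@@H]1C(=O)/C=C/C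
F2 | step 7 | kinetic tert-butyldimethylsilyl enol ether of the acetyl group of F1 | C=C(O[Si](C)(C)C(C)(C)C)[C@]1(C)CC[C@@H](O[Si](C)(C)C(C)(C)C)[C@@H]1C(=O)/C=C/C
F3 | step 19 | 8α-hydroperoxide corresponding to diol 30 | CC1=C[C@@H](OO)[C@]2(C)CC[C@](O)(C(C)C)[C@@H]2[C@H](OC(=O)c2ccc(O[Si](C)(C)C(C)(C)C)cc2)C1
F4 | step 11 | 4α-alcohol, C-4 epimer of 18 | C[C@@H]1C=C[C@]2(C)CC[C@@H](O[Si](C)(C)C(C)(C)C)[C@@H]2[C@@H](O)C1
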